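Numbering: C1 (beside quaternary C8) and C5 are the prenylated bridgeheads and C9 is the bridging ketone. Ring A = C1–C2–C3–C4–C5–C9 (aroylated, enolised diketone); ring B = C1–C8–C7–C6–C5–C9.
Enabling feature: read from C5, C6–C7–C8(CH3)(4-methylpent-3-enyl) is a geranyl chain, and C1 lies between the C2 and C9 carbonyls. A carbene at C1 of a preformed ring A can therefore span the C7=C8 alkene.
Retrosynthetic cuts, in order: C3–aroyl; the =C(CH3)2 ends of the C5 and C7 prenyl groups, with the C5 allyl group traced back to an O–(CH2)3 tether from the C4 oxygen; C1–prenyl and C7–allyl, restoring a temporary C1–C7 bond; C1–C7 and C1–C8 (cyclopropane to diazo dione plus alkene); then C3–C4, C1–C2, C5–C6 and C5–C9.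
Forward order of rings: lactone (later the dihydropyran), ring A, then the cyclopropane and the five-membered ring C1–C9–C5–C6–C7 in one step. Ring B arises when a cuprate cuts C1–C7, and the dihydropyran is opened near the end.
Stereochemistry: C5 comes from a catalytic asymmetric phase-transfer geranylation. C1, C7 and C8 follow from C5, the short tether and the (E)-alkene in the cyclopropanation. C7 is inverted in the SN2 opening, and C1 is then dictated by the bicycle.

Key step: step 6

Remark 1: the (S,S)-configured spiro ammonium bromide of step 2 is assumed to give (R)-5; if the sense of induction is the opposite, its equally available (R,R)-enantiomer is taken.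
Remark 2: locants C1–C9 are those of the target in all intermediates; geranyl = (2E)-3,7-dimethylocta-2,6-dien-1-yl and prenyl = 3-methylbut-2-en-1-yl; "4,5-(epoxypropano)" means an O–CH2CH2CH2 bridge with O on C4 and CH2 on C5; enolised triketones are drawn as the C4-enol tautomer of the target.

Step 1
Reactants: 1 δ-valerolactone (oxan-2-one); 2 N-methoxy-N-methylacetamide
Product: 3 3-acetyloxan-2-one (racemic, enolisable)
Conditions: LiN(i-Pr)2 (1.1 equiv), THF, −78 °C; 2, −78 → −20 °C; aq. HCl
Reagents that add atoms: none
Why: Crossed Claisen acylation (forms C5–C9): the lactone lithium enolate adds to the N-methoxy-N-methylamide and the chelated tetrahedral adduct lasts until the quench, so double acylation and proton transfer are avoided, and the new centre is enolisable and of no consequence.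

Step 2
Reactants: 3 3-acetyloxan-2-one; 4 geranyl bromide
Product: 5 (3R)-3-acetyl-3-geranyloxan-2-one
Conditions: 4 (1.2 equiv), (11bS,11'bS)-2,2',6,6'-tetrakis(3,4,5-trifluorophenyl)-3,3',5,5'-tetrahydro-4,4'-spirobi[dinaphtho[2,1-c:1',2'-e]azepin]-4-ium bromide (2 mol %), Cs2CO3 (solid), toluene, −20 °C
Reagents that add atoms: none
Why: Asymmetric phase-transfer C-alkylation of an α-acyl lactone enolate with an allylic bromide, a known route to all-carbon quaternary centres: the C2-symmetric ammonium cation shields one face of the ion pair, SN2 attack at the primary carbon of 4 keeps the (E)-alkene, and C5 is set here as (R).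

Step 3
Reactants: 5 (3R)-3-acetyl-3-geranyloxan-2-one; 6 1-acetyl-1H-benzotriazole
Product: 7 1-[(3R)-3-geranyl-2-oxooxan-3-yl]butane-1,3-dione
Conditions: MgBr2·OEt2 (2.5 equiv), i-Pr2NEt (3 equiv), 6 (1.2 equiv), CH2Cl2, rt
Reagents that add atoms: none
Why: Soft-enolisation C-acylation of a methyl ketone (magnesium chelate, amine base, N-acylbenzotriazole donor) forms C1–C2 without strong base; the acetyl CH3 is the only enolisable site and quaternary C5 is untouched.

Step 4
Reactants: 7 1-[(3R)-3-geranyl-2-oxooxan-3-yl]butane-1,3-dione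
Product: 8 2-diazo-1-[(3R)-3-geranyl-2-oxooxan-3-yl]butane-1,3-dione
Conditions: 4-acetamidobenzenesulfonyl azide, Et3N, MeCN, 0 °C → rt
Reagents that add atoms: 4-acetamidobenzenesulfonyl azide, CC(=O)Nc1ccc(cc1)S(=O)(=O)N=[N+]=[N-]
Why: Regitz diazo transfer to the only doubly activated methylene (C1); installing the diazo group before ring closure keeps C4 and C9 different in every later intermediate, so C5 cannot racemise through a symmetric trione.

Step 5
Reactants: 8 2-diazo-1-[(3R)-3-geranyl-2-oxooxan-3-yl]butane-1,3-dione
Product: 10 (4aS)-6-diazo-4a-geranyl-2,3,4,4a-tetrahydro-5H-chromene-5,7(6H)-dione, via hydroxypropyl diazo trione 9 (not isolated)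
Conditions: LiN(SiMe3)2 (2.2 equiv), THF, −78 → −20 °C; AcOH; then pyridinium p-toluenesulfonate (10 mol %), 4 Å MS, toluene, 50 °C
Reagents that add atoms: none
Why: Proposed new method: the diazo group leaves C3H3 as the only acidic site, and its lithium enolate attacks the lactone carbonyl C4 in a six-membered Claisen closure driven by the stable C2/C4 diketone enolate (reversible O-acylation drains into C-acylation); mild acid then condenses the freed alcohol with C4, the only carbonyl in reach that can form an enol ether because C9 has no α-hydrogen, which fixes the site of enol protection. The closest known reactions are the base-induced cyclisation of 4,4-disubstituted 3,5-dioxohexanoates to cyclohexane-1,3,5-triones and the aldol reactions of lithium enolates of α-diazo-β-keto compounds, but a Claisen closure with the diazo group in place has not been described; C5 is not touched.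

Step 6
Reactants: 10 (4aS)-6-diazo-4a-geranyl-2,3,4,4a-tetrahydro-5H-chromene-5,7(6H)-dione
Product: 11 (1S,5S,7S,8S)-8-methyl-8-(4-methylpent-3-enyl)-4,5-(epoxypropano)-1,7-cyclobicyclo[3.3.1]non-3-ene-2,9-dione (extra C1–C7 bond; cyclopropane C1–C7–C8; CH3 on C8 cis to C6)
Conditions: Cu(hfacac)2 (copper bis(hexafluoroacetylacetonate), 5 mol %), PhCF3, 100 °C, slow addition of 10
Reagents that add atoms: none
Why: Cu(hfacac)2 (divalent copper, reduced by the diazo compound to the active monovalent copper chelate) binds C1 of 10, N2 leaves, and an electrophilic copper carbene results whose C2–C1–C9 plane is the plane of ring A. The closest known reaction type is the copper- or rhodium-catalysed intramolecular cyclopropanation of 2-diazo-1,3-dicarbonyl compounds bearing a 4-alkenyl chain, which gives 1-acylbicyclo[3.1.0]hexan-2-ones. The alkene, held over one face of ring A by the C5–C6 bond, bonds first through its less substituted carbon C7 (5-exo closure of the ring C1–C9–C5–C6–C7) while charge builds at tertiary C8, and in the same asynchronous concerted event the C1–Cu electrons close the three-membered ring onto C8 (formal [2+1] addition). C1 and C7 are controlled by C5, because the three-atom tether allows only the cis-fused bicyclo[3.1.0]hexanone with C7 on the ring A face that bears C6 and C8 on the side away from the C2–C3–C4 bridge; C8 is controlled by suprafacial addition to the (E)-alkene, which leaves CH3 cis to C6 and the 4-methylpent-3-enyl chain cis to H7. The proximal alkene must win over the distal alkene, C–H insertion and Wolff ring contraction: the distal alkene would need a nine-membered ring, the other C5 substituent has no alkene and its C–H bonds are tied back in the dihydropyran away from C1, and a copper chelate disfavours insertion and rearrangement. The cyclopropane must also survive rather than open to a dihydrofuran or a diene, which is secured because heterolysis of C1–C8 would demand a C1=C2 or C1=C9 enolate at a bridgehead of a bicyclo[3.2.1]octane.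

Step 7
Reactants: 11 tetracyclic cyclopropane; 12 allyltributylstannane; 13 prenyl bromide
Product: 15 (1R,5S,7R,8S)-7-allyl-8-methyl-8-(4-methylpent-3-enyl)-1-prenyl-4,5-(epoxypropano)bicyclo[3.3.1]non-3-ene-2,9-dione, via bridgehead lithium enolate 14 (not isolated)
Conditions: 12, n-BuLi, THF, −78 °C; CuBr·SMe2 (0.5 equiv per allyllithium) to give (CH2=CHCH2)2CuLi (2 equiv); 11, Et2O/THF, −78 → −30 °C; then 13 (5 equiv), DMPU, −78 °C → rt; aq. NH4Cl
Reagents that add atoms: none
Why: Homoconjugate addition of an organocuprate to a doubly activated cyclopropane followed by bridgehead enolate alkylation: C8 is quaternary, so SN2 attack comes at C7 anti to the C1–C7 bond (the bond that stands nearly perpendicular to ring A and overlaps best with the C2 carbonyl), which inverts C7 to (R), enlarges the five-membered ring to ring B and releases the ring strain, and enolate 14 can take up prenyl bromide only on its exocyclic lobe, which fixes C1.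

Step 8
Reactants: 16 3-hydroxybenzoic acid
Product: 17 tert-butyldimethylsilyl 3-(tert-butyldimethylsilyloxy)benzoate
Conditions: t-BuMe2SiCl (2.2 equiv), imidazole (4.4 equiv), DMF, rt
Reagents that add atoms: tert-butyldimethylsilyl chloride, C[Si](C)(Cl)C(C)(C)C
Why: Standard imidazole-promoted silylation covers the phenol and turns the acid into the silyl ester needed for the next step.

Step 9
Reactants: 17 tert-butyldimethylsilyl 3-(tert-butyldimethylsilyloxy)benzoate
Product: 18 3-(tert-butyldimethylsilyloxy)benzoyl chloride
Conditions: (COCl)2 (1.2 equiv), DMF (cat.), CH2Cl2, 0 °C → rt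
Reagents that add atoms: oxalyl chloride, ClC(=O)C(Cl)=O
Why: Silyl esters are converted by the chloroiminium salt from oxalyl chloride and DMF into acid chlorides without release of HCl, so the aryl silyl ether survives.

Step 10
Reactants: 15 bicyclic enol ether; 18 3-(tert-butyldimethylsilyloxy)benzoyl chloride
Product: 20 (1S,5S,7R,8S)-7-allyl-3-[3-(tert-butyldimethylsilyloxy)benzoyl]-8-methyl-8-(4-methylpent-3-enyl)-1-prenyl-4,5-(epoxypropano)bicyclo[3.3.1]non-3-ene-2,9-dione, via C3-lithio enol ether 19 (not isolated)
Conditions: lithium 2,2,6,6-tetramethylpiperidide (1.5 equiv, from the amine and n-BuLi), THF, −78 °C; 18, −78 → −40 °C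
Reagents that add atoms: none
Why: Vinylic lithiation and C-acylation as established for alkyl enol ethers of bicyclo[3.3.1]nonane-2,4,9-triones: with both bridgeheads quaternary, C3–H is the only acidic proton, the hindered amide does not add to the ketones, and no stereocentre is affected (the C1 descriptor changes only through priorities).

Step 11
Reactants: 20 C3-aroylated enol ether
Product: 21 (1S,5S,7R,8S)-7-allyl-3-[3-(tert-butyldimethylsilyloxy)benzoyl]-4-hydroxy-8-methyl-8-(4-methylpent-3-enyl)-5-[3-(phenylselanyl)propyl]-1-prenylbicyclo[3.3.1]non-3-ene-2,9-dione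
Conditions: PhSeH (2 equiv), NaH (2 equiv), THF/HMPA 4:1, 65 °C; aq. HCl (pH 3)
Reagents that add atoms: benzeneselenol, [SeH]c1ccccc1
Why: SN2 O-dealkylation of a vinylogous ester by a soft nucleophile, the process behind halide-induced demethylation of methyl enol ethers of this triketone class and selenolate cleavage of lactones: PhSe− attacks the primary O–CH2 carbon, the aroyl-stabilised triketone enolate leaves, reversible addition at C4 is unproductive, and one step frees the C4 enol and turns the tether into a latent allyl group.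

Step 12
Reactants: 21 selenide
Product: 23 (1S,5S,7R,8S)-5,7-diallyl-3-[3-(tert-butyldimethylsilyloxy)benzoyl]-4-hydroxy-8-methyl-8-(4-methylpent-3-enyl)-1-prenylbicyclo[3.3.1]non-3-ene-2,9-dione, via selenoxide 22 (not isolated)
Conditions: mCPBA (1.0 equiv), CH2Cl2, −78 °C; i-Pr2NH (3 equiv), → 40 °C; aq. HCl (pH 3)
Reagents that add atoms: none
Why: Selenium is oxidised at −78 °C far faster than the trisubstituted alkenes are epoxidised, the selenoxide undergoes syn elimination through its only β-hydrogens to give the terminal alkene, and the amine scavenges the selenenic acid before it can add to the prenyl groups.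

Step 13
Reactants: 23 diallyl triketone; 24 2-methyl-2-butene
Product: 25 (1S,5S,7R,8S)-3-[3-(tert-butyldimethylsilyloxy)benzoyl]-4-hydroxy-8-methyl-8-(4-methylpent-3-enyl)-1,5,7-triprenylbicyclo[3.3.1]non-3-ene-2,9-dione
Conditions: second-generation Hoveyda–Grubbs catalyst (10 mol %), 24/CH2Cl2 1:1, 40 °C
Reagents that add atoms: none
Why: Olefin cross-metathesis, the standard allyl-to-prenyl conversion on this skeleton: only the two monosubstituted alkenes react, the trisubstituted ones are inert or exchange degenerately, the large excess of 24 outruns ring closure between the two allyl groups, and the hydrogen-bonded enol is no more acidic than carboxylic acids that the catalyst tolerates.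

Step 14
Reactants: 25 silyl ether of the target
Product: 26 CNP0406274.2, (1S,5S,7R,8S)-4-hydroxy-3-(3-hydroxybenzoyl)-8-methyl-8-(4-methylpent-3-enyl)-1,5,7-triprenylbicyclo[3.3.1]non-3-ene-2,9-dione
Conditions: Bu4NF (1.2 equiv), AcOH (1.2 equiv), THF, 0 °C
Reagents that add atoms: none
Why: Fluoride cleaves the aryl silyl ether, and the acetic acid buffer leaves the enolised triketone, the four trisubstituted alkenes and all stereocentres alone.

Compound list
1 | δ-valerolactone (oxan-2-one) | O=C1CCCCO1 | starting material
2 | N-methoxy-N-methylacetamide | CC(=O)N(C)OC | starting material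
3 | 3-acetyloxan-2-one (racemic) | CC(=O)C1CCCOC1=O | intermediate
4 | geranyl bromide | CC(C)=CCC/C(C)=C/CBr | starting material
5 | (3R)-3-acetyl-3-geranyloxan-2-one | CC(C)=CCC/C(C)=C/C[C@@]1(C(C)=O)CCCOC1=O | intermediate
6 | 1-acetyl-1H-benzotriazole | CC(=O)n1nnc2ccccc12 | starting material
7 | 1-[(3R)-3-geranyl-2-oxooxan-3-yl]butane-1,3-dione | CC(C)=CCC/C(C)=C/C[C@@]1(C(=O)CC(C)=O)CCCOC1=O | intermediate
8 | 2-diazo-1-[(3R)-3-geranyl-2-oxooxan-3-yl]butane-1,3-dione | CC(C)=CCC/C(C)=C/C[C@@]1(C(=O)C(=[N+]=[N-])C(C)=O)CCCOC1=O | intermediate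
9 | (4S)-2-diazo-4-geranyl-4-(3-hydroxypropyl)cyclohexane-1,3,5-trione | CC(C)=CCC/C(C)=C/C[C@@]1(CCCO)C(=O)CC(=O)C(=[N+]=[N-])C1=O | intermediate (not isolated)
10 | (4aS)-6-diazo-4a-geranyl-2,3,4,4a-tetrahydro-5H-chromene-5,7(6H)-dione (key-step precursor) | CC(C)=CCC/C(C)=C/C[C@@]12CCCOC1=CC(=O)C(=[N+]=[N-])C2=O | intermediate
11 | (1S,5S,7S,8S)-8-methyl-8-(4-methylpent-3-enyl)-4,5-(epoxypropano)-1,7-cyclobicyclo[3.3.1]non-3-ene-2,9-dione (key-step product) | CC(C)=CCC[C@@]1(C)[C@@H]2C[C@@]34CCCOC3=CC(=O)[C@@]12C4=O | intermediate
12 | allyltributylstannane | C=CC[Sn](CCCC)(CCCC)CCCC | starting material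
13 | prenyl bromide | CC(C)=CCBr | starting material
14 | bridgehead lithium enolate (C1 carbanion delocalised into C2=O and C9=O; C7 allyl) | [Li+].CC(C)=CCC[C@@]1(C)[C@H](CC=C)C[C@@]23CCCOC2=CC([O-])=C1C3=O | intermediate (not isolated)
15 | (1R,5S,7R,8S)-7-allyl-8-methyl-8-(4-methylpent-3-enyl)-1-prenyl-4,5-(epoxypropano)bicyclo[3.3.1]non-3-ene-2,9-dione | CC(C)=CCC[C@@]1(C)[C@H](CC=C)C[C@@]23CCCOC2=CC(=O)[C@]1(CC=C(C)C)C3=O | intermediate
16 | 3-hydroxybenzoic acid | OC(=O)c1cccc(O)c1 | starting material
17 | tert-butyldimethylsilyl 3-(tert-butyldimethylsilyloxy)benzoate | CC(C)(C)[Si](C)(C)OC(=O)c1cccc(O[Si](C)(C)C(C)(C)C)c1 | intermediate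
18 | 3-(tert-butyldimethylsilyloxy)benzoyl chloride | ClC(=O)c1cccc(O[Si](C)(C)C(C)(C)C)c1 | intermediate
19 | C3-lithio derivative of 15 | CC(C)=CCC[C@@]1(C)[C@H](CC=C)C[C@@]23CCCOC2=C([Li])C(=O)[C@]1(CC=C(C)C)C3=O | intermediate (not isolated)
20 | (1S,5S,7R,8S)-7-allyl-3-[3-(tert-butyldimethylsilyloxy)benzoyl]-8-methyl-8-(4-methylpent-3-enyl)-1-prenyl-4,5-(epoxypropano)bicyclo[3.3.1]non-3-ene-2,9-dione | CC(C)=CCC[C@@]1(C)[C@H](CC=C)C[C@@]23CCCOC2=C(C(=O)c4cccc(O[Si](C)(C)C(C)(C)C)c4)C(=O)[C@]1(CC=C(C)C)C3=O | intermediate
21 | (1S,5S,7R,8S)-7-allyl-3-[3-(tert-butyldimethylsilyloxy)benzoyl]-4-hydroxy-8-methyl-8-(4-methylpent-3-enyl)-5-[3-(phenylselanyl)propyl]-1-prenylbicyclo[3.3.1]non-3-ene-2,9-dione | CC(C)=CCC[C@@]1(C)[C@H](CC=C)C[C@]2(CCC[Se]c3ccccc3)C(=O)[C@@]1(CC=C(C)C)C(=O)C(C(=O)c1cccc(O[Si](C)(C)C(C)(C)C)c1)=C2O | intermediate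
22 | selenoxide of 21 (configuration at selenium undefined) | CC(C)=CCC[C@@]1(C)[C@H](CC=C)C[C@]2(CCC[Se](=O)c3ccccc3)C(=O)[C@@]1(CC=C(C)C)C(=O)C(C(=O)c1cccc(O[Si](C)(C)C(C)(C)C)c1)=C2O | intermediate (not isolated)
23 | (1S,5S,7R,8S)-5,7-diallyl-3-[3-(tert-butyldimethylsilyloxy)benzoyl]-4-hydroxy-8-methyl-8-(4-methylpent-3-enyl)-1-prenylbicyclo[3.3.1]non-3-ene-2,9-dione | CC(C)=CCC[C@@]1(C)[C@H](CC=C)C[C@]2(CC=C)C(=O)[C@@]1(CC=C(C)C)C(=O)C(C(=O)c1cccc(O[Si](C)(C)C(C)(C)C)c1)=C2O | intermediate
24 | 2-methyl-2-butene | CC=C(C)C | starting material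
25 | tert-butyldimethylsilyl ether of the target (phenol oxygen) | CC(C)=CCC[C@@]1(C)[C@H](CC=C(C)C)C[C@]2(CC=C(C)C)C(=O)[C@@]1(CC=C(C)C)C(=O)C(C(=O)c1cccc(O[Si](C)(C)C(C)(C)C)c1)=C2O | intermediate
26 | CNP0406274.2, (1S,5S,7R,8S) | CC(C)=CCC[C@@]1(C)[C@H](CC=C(C)C)C[C@]2(CC=C(C)C)C(=O)[C@@]1(CC=C(C)C)C(=O)C(C(=O)c1cccc(O)c1)=C2O | target

Total steps: 14. Longest linear sequence: 12 (steps 1–7 and 10–14).

Steps most likely to fail

Step 5. The enolate next to the diazo group may decompose before the C3–C4 bond forms, either by electrocyclic closure onto the diazo nitrogen or by deacylation through the released alkoxide. The fallback sets out from 7 and returns at 10, and uses only known reactions.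
- Compound 7 is converted with LiN(i-Pr)2 (3 equiv) into its dianion. The terminal carbon C3 closes onto the lactone (the known cyclisation of 3,5-dioxohexanoates) to give achiral 4-geranyl-4-(3-hydroxypropyl)cyclohexane-1,3,5-trione F1.
- Pyridinium p-toluenesulfonate condenses the alcohol with one of the two equivalent carbonyls to give racemic 4a-geranyl-2,3,4,4a-tetrahydro-5H-chromene-5,7(6H)-dione F2.
- The C5 information of step 2 is lost at the symmetric trione, so step 2 may then be run with Bu4NBr.
- Preparative chromatography on a chiral stationary phase delivers (4aS)-4a-geranyl-2,3,4,4a-tetrahydro-5H-chromene-5,7(6H)-dione F3. The unwanted enantiomer is hydrolysed back to the achiral trione and recycled.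
- Regitz diazo transfer to C1 of the resolved material gives 10.

Step 7. Substitution at C7, a secondary carbon next to quaternary C8, may be so slow that 1,2-addition of the allyl reagent to the strained C9 ketone, addition–elimination at C4 or electron-transfer cleavage of the cyclopropane takes over. The bridgehead enolate may also alkylate sluggishly. The fallback sets out from 11 and returns at 15.
- Sodium benzeneselenolate, a small, soft and non-basic nucleophile with good precedent on doubly activated cyclopropanes, opens C1–C7 at C7 with inversion at or below room temperature.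
- The enolate is trapped with 13 to give (1R,5S,7R,8R)-8-methyl-8-(4-methylpent-3-enyl)-7-(phenylselanyl)-1-prenyl-4,5-(epoxypropano)bicyclo[3.3.1]non-3-ene-2,9-dione F4.
- Keck radical allylation with 12 and AIBN in benzene at 80 °C replaces selenium by allyl. The C7 radical should be attacked on its exo face, because the endo face looks into ring A, so the same (7R) configuration is expected.

Step 6. The closure builds two adjacent quaternary carbons in a strained tetracycle. Wolff ring contraction, carbene dimerisation or attack on the distal alkene may therefore compete with the planar, ring-bound carbene. The fallback sets out from 8 and returns at 11, forming the same two bonds before ring A exists.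
- The open-chain diazo diketone 8 is decomposed with Rh2(OAc)4 or Cu(hfacac)2, the classical closure to a 1-acylbicyclo[3.1.0]hexan-2-one.
- This gives 1-acetyl-6-methyl-6-(4-methylpent-3-enyl)spiro[bicyclo[3.1.0]hexane-3,3'-oxane]-2,2'-dione F5 (1S,5R,7S,8S in target numbering). Facial selectivity relative to C5 is no longer enforced there, so a diastereomer has to be separated.
- LiN(SiMe3)2 then closes the acetyl CH3 onto the lactone carbonyl, which is possible only for the isomer with these groups cis. The product is (1S,5S,7S,8S)-5-(3-hydroxypropyl)-8-methyl-8-(4-methylpent-3-enyl)-1,7-cyclobicyclo[3.3.1]nonane-2,4,9-trione F6.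
- Pyridinium p-toluenesulfonate converts this into 11.

Further compounds
F1 | step 5 | 4-geranyl-4-(3-hydroxypropyl)cyclohexane-1,3,5-trione (achiral) | CC(C)=CCC/C(C)=C/CC1(CCCO)C(=O)CC(=O)CC1=O
F2 | step 5 | racemic 4a-geranyl-2,3,4,4a-tetrahydro-5H-chromene-5,7(6H)-dione | CC(C)=CCC/C(C)=C/CC12CCCOC1=CC(=O)CC2=O
F3 | step 5 | (4aS)-4a-geranyl-2,3,4,4a-tetrahydro-5H-chromene-5,7(6H)-dione | CC(C)=CCC/C(C)=C/C[C@@]12CCCOC1=CC(=O)CC2=O
F4 | step 7 | (1R,5S,7R,8R)-8-methyl-8-(4-methylpent-3-enyl)-7-(phenylselanyl)-1-prenyl-4,5-(epoxypropano)bicyclo[3.3.1]non-3-ene-2,9-dione | CC(C)=CCC[C@@]1(C)[C@H]([Se]c2ccccc2)C[C@@]23CCCOC2=CC(=O)[C@]1(CC=C(C)C)C3=O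
F5 | step 6 | 1-acetyl-6-methyl-6-(4-methylpent-3-enyl)spiro[bicyclo[3.1.0]hexane-3,3'-oxane]-2,2'-dione (1S,5R,7S,8S in target numbering) | CC(C)=CCC[C@@]1(C)[C@@H]2C[C@]3(CCCOC3=O)C(=O)[C@]12C(C)=O
F6 | step 6 | (1S,5S,7S,8S)-5-(3-hydroxypropyl)-8-methyl-8-(4-methylpent-3-enyl)-1,7-cyclobicyclo[3.3.1]nonane-2,4,9-trione | CC(C)=CCC[C@@]1(C)[C@@H]2C[C@]3(CCCO)C(=O)[C@]12C(=O)CC3=O
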